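## Structural features

The target is a flavanone: benzene ring A is fused to the oxygen heterocycle ring C (a chroman-4-one), and C2 carries a 2,4-dihydroxyphenyl ring B and is a stereocentre of S configuration. Ring A is a phloroglucinol core whose three oxygens have three different fates (O1 in ring C, a methyl ether at C5, a free hydroxyl at C7). Between the two exocyclic oxygens, at C6, it carries the chain CH2–CH(CH2CH=CMe2)–CMe2OH. The chain methine is the second stereocentre (S); it lies seven bonds from C2, so the two centres are not neighbours, cannot influence each other, and each needs its own source of asymmetry. Three elements are fragile: C2 (epimerised through ring opening to the 2′-hydroxychalcone under base), the tertiary alcohol (placed to cyclise with the C7 hydroxyl to a 2,2-dimethylchroman under acid), and the trisubstituted alkene (sensitive to acid and to hydrogenation). The real difficulty is therefore regiochemistry on ring A (which oxygen is methylated, and whether the carbonyl enters at C4a or C8) together with a chain stereocentre remote from all ring functionality. The key step uses the fact that the carbonyl carbon C4 is bonded to C4a and C3 while O1 sits ortho to C4a: ring C divides into a ring A 2-iodophenol, carbon monoxide and an arylacetylene that brings C3, C2 and ring B.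

## Logic of the disconnections

**27 to 26.** The three phenolic O–H bonds (O7, O2′, O4′) are traced back to O–Si bonds. Silyl ethers are chosen over acetals so that the last step is buffered fluoride: acid would invite chroman formation from the chain alcohol and the C7 hydroxyl, and base would open ring C. Nothing is gained in skeleton; the demand is a near-neutral desilylation.

**26 to 25.** The C2–H and C3–H bonds are removed to reach the planar flavone. This deletes the ring C stereocentre, which can then be set last by a catalyst. The forward step must deliver hydride to one face of a β-aryl, β-oxy enone without help from the remote chain centre, and must spare the alkene and the C4 carbonyl.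

**25 to 18, 21 and 22.** The bonds C4a–C4, C4–C3 and O1–C2 are cut. All three meet around C4, so ring C and ring B are removed together and the synthesis becomes convergent. The demand is an iodide exactly at C4a with O1–H free and O7 blocked, closure to the six-membered ring and not the five-membered one, and a chain alcohol and alkene that stay spectators.

**21 to 20 to 19.** The alkyne carbon–carbon bond is traced to a formyl group by one-carbon homologation, and the O–Si bonds to the free diphenol. The homologation must be aprotic because of the aryl silyl ethers.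

**18 to 17 to 15.** The C4a–I bond and the O1 acetal are cut. Electrophilic iodination of a ring A phenol would have to choose between C4a and C8, which are electronically alike. The C–I bond is therefore traced to a C–Li bond placed between two cooperating directing groups (the O1 acetal and the O5 methyl ether), while O7 carries a bulky, non-coordinating silyl group. The demand is metalation in the presence of a tertiary alkoxide, an iodine source that spares the alkene, and a mild acetal cleavage.

**15 to 13.** The two C–CH3 bonds of the carbinol are cut. The tertiary alcohol becomes a latent ester, so the stereocentre sits α to a carbonyl where auxiliary chemistry can set it. The intermediate ketone must not enolise.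

**13 to 12 to 9 and 10.** The ester C–O bond is exchanged for the imide C–N bond, and the bond from the α-carbon to the prenyl CH2 is cut. An allylic bromide is an ideal electrophile. The other possible cut, at the arylmethyl bond, would need a 2,4,6-trioxygenated benzyl halide that ionises readily. The demand is facial control by the auxiliary.

**9 to 6 and 7; 6 to 5 to 3 and 4.** The N-acyl bond is cut, then the bond between the benzylic carbon and the α-carbon (as an alkene from an olefination). The formyl carbon of the aldehyde becomes the benzylic CH2. The hydrogenation must come before any prenyl alkene exists.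

**3 to 2 to 1.** The O–Si and O–CH2OMe bonds are cut. Compound 1 already carries the O5 methyl group and two hydroxyls that differ by chelation, so no symmetric triol has to be desymmetrised. The first alkylation must be site-selective.

## Other disconnections considered

**Alternative 1:** The cut lies in the chain, not in ring C: the benzylic CH2–CH bond and the O7–acyl bond are formed together to give lactone A3.
- **Forward step:** a chiral N-heterocyclic carbene turns α-chloroaldehyde A2 into an azolium enolate by loss of HCl, base releases the ortho-quinone methide from sulfone A1, and a formal [4+2] annulation closes the lactone. A methyl Grignard reagent would then open A3 to the C7 phenol and the carbinol at once.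
- **In its favour:** the chain centre is set catalytically with no auxiliary; the lactone protects O7 and serves as the carboxyl; O7 and O1 are distinguished by construction; the halogen at C4a is present before the chain is made. On step count for the chain it is the better plan, since steps 5 to 8 would shrink to two operations. On convergence it is equal, because A3 could feed the same carbonylative union.
- **Against it here:** annulations of this kind normally use a substituted methide carbon, whereas the unsubstituted methide from A1 is more reactive and prone to self-reaction. The only stereocentre of A3 sits α to an aryl ester and can enolise under the basic conditions and again at the ketone stage of the opening. A1 is itself a pentasubstituted arene that needs the same oxygen differentiation plus a regioselective bromination. A bromide is a poorer carbonylation partner than an iodide, and the freed C7 phenol would need protection again.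
- **Comparison:** structurally it competes with the chain-building steps, not with step 13. Mechanistically it replaces auxiliary control by catalyst control, which is more elegant but less predictable for this substitution pattern. The chosen plan is longer and more dependable.

**Alternative 2:** The chain CH–CH2 bond and the carbinol C–O bond are cut at the very end.
- **Forward step:** the alkene of 6-prenylflavanone A4 attacks the dimethylallyl cation released from 10 by a halide-abstracting silver salt, and water traps the tertiary cation to give A5, the triacetate of the target.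
- **In its favour:** it is the shortest conceivable route, it mirrors the likely biogenesis, and the chain needs no protecting-group planning. On step count it is clearly the better plan. On ring construction the two plans are equal, since no new ring is needed.
- **Against it here:** nothing controls the new chain centre, because the cation is achiral and C2 is seven bonds away, so a mixture of chain epimers must be expected. The product carries a new prenyl alkene as reactive as the starting one, so further alkylation competes. The tertiary cation can lose a proton or be captured by the neighbouring acetoxy oxygen instead of water. The allyl cation can also react at its tertiary end or with an arene. The strong acid set free threatens C2 and the new alcohol.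
- **Comparison:** it is a free carbocation process set against a defined organometallic cycle, and it is worse on every selectivity that matters for a single stereoisomer.

**Alternative 3:** Three ring A bonds (C6–C7, C4a–C5, C7–C8) are cut, so ring A is built around the chain.
- **Forward step:** heating cyclobutenone A6 with alkynyl ether A7 opens the four-membered ring to a vinylketene, which undergoes [2+2] addition to the alkyne; four-electron opening, six-electron closure and tautomerisation then give phenol A8.
- **In its favour:** the mechanism fixes the substitution pattern of ring A, with the chain between the methoxy group and the new hydroxyl and three oxygens that emerge already different. On regiochemical certainty of ring A it is the better plan, since the chosen route needs steps 1, 2, 9 and 10 and a chelation argument. Conditions are neutral and thermal, and the reliability of the pericyclic cascade is equal to that of the chosen organometallic step.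
- **Against it here:** a phloroglucinol ring is cheap to buy, so building it from acyclic pieces spends steps where none are needed. A7 needs the chain centre (set by an alkylation like step 6) and then several steps to the alkynyl ether; A6 is a sensitive silyl enol ether; the chain alkene is a possible ketene partner. In A8 the free hydroxyl is O7 and the silylated one is O1, so protecting groups must be exchanged before C4a can be functionalised, and ring C and C2 are still to come.
- **Comparison:** better on ring A regiochemistry, equal on mechanistic soundness, worse on step economy.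

Key step: step 13

**Remarks before the steps**
- Check of structures: the target is a 5-methoxy-7-hydroxyflavanone with 2S configuration and an S-configured chain methine; the key-step precursor and product are consistent with it and need no structural correction. Their skeletons are kept, but O7 and both ring B oxygens are carried as triisopropylsilyl ethers instead of acetals, for the regiochemical and end-game reasons given above.
- Assumption: 1 is purchased as a catalogue compound.
- Assumption: (S)-DTBM-SEGPHOS is written for the ligand antipode that delivers hydride to the Re face of C2; if a model 2-arylchromone shows the opposite sense, the (R) ligand is used with no other change.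

## Route

**Step 1**
Reactants: 1 2,4-dihydroxy-6-methoxybenzaldehyde
Product: 2 2-hydroxy-6-methoxy-4-(methoxymethoxy)benzaldehyde
Conditions: MOMCl (1.05 equiv), i-Pr2NEt, CH2Cl2, 0 °C
Reagents that add atoms: chloromethyl methyl ether, COCCl
Why: The hydroxyl para to the formyl group is the more acidic and is not hydrogen-bonded, whereas the ortho hydroxyl is chelated to the carbonyl oxygen, so one equivalent of the chloromethyl ether should alkylate O4 only (Williamson-type O-alkylation with chelation-based site selectivity); this acetal later directs metalation to the future C4a.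

**Step 2**
Reactants: 2 2-hydroxy-6-methoxy-4-(methoxymethoxy)benzaldehyde
Product: 3 2-methoxy-4-(methoxymethoxy)-6-(triisopropylsilyloxy)benzaldehyde
Conditions: TIPSCl, imidazole, DMAP (cat.), DMF, 40 °C
Reagents that add atoms: chlorotriisopropylsilane, CC(C)[Si](Cl)(C(C)C)C(C)C
Why: Silyl ether formation at the chelated phenol needs a nucleophilic catalyst and gentle heating but is otherwise standard; the chloride is preferred to the triflate, which could activate the acetal, and the bulky non-coordinating silyl ether is what later shields C8.

**Step 3**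
Reactants: 3 2-methoxy-4-(methoxymethoxy)-6-(triisopropylsilyloxy)benzaldehyde; 4 benzyl (triphenylphosphoranylidene)acetate
Product: 5 benzyl (2E)-3-[2-methoxy-4-(methoxymethoxy)-6-(triisopropylsilyloxy)phenyl]prop-2-enoate
Conditions: PhMe, 100 °C
Reagents that add atoms: none
Why: Wittig olefination with a stabilised ylide under neutral conditions should preserve the ortho silyl ether and give the E alkene, whose geometry no longer matters after step 4.

**Step 4**
Reactants: 5 benzyl (2E)-3-[2-methoxy-4-(methoxymethoxy)-6-(triisopropylsilyloxy)phenyl]prop-2-enoate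
Product: 6 3-[2-methoxy-4-(methoxymethoxy)-6-(triisopropylsilyloxy)phenyl]propanoic acid
Conditions: H2 (1 atm), Pd/C, EtOAc, rt
Reagents that add atoms: none
Why: Heterogeneous hydrogenation should saturate the conjugated alkene and hydrogenolyse the benzyl ester in one operation; the acetal, silyl ether and aryl ethers are inert and no other alkene is present yet.

**Step 5**
Reactants: 6 3-[2-methoxy-4-(methoxymethoxy)-6-(triisopropylsilyloxy)phenyl]propanoic acid; 7 (4S)-4-benzyl-1,3-oxazolidin-2-one
Product: 9 (4S)-4-benzyl-3-{3-[2-methoxy-4-(methoxymethoxy)-6-(triisopropylsilyloxy)phenyl]propanoyl}-1,3-oxazolidin-2-one, via mixed pivalic anhydride 8 (not isolated)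
Conditions: t-BuCOCl, Et3N, THF, −20 °C; then LiCl, 7, −20 °C → rt
Reagents that add atoms: none
Why: N-acylation of the oxazolidinone through the mixed anhydride with LiCl/Et3N activation is a standard way to load the auxiliary without strong base; the oxazolidinone should attack the less hindered carbonyl of 8 and release pivalate.

**Step 6**
Reactants: 9 (4S)-4-benzyl-3-{3-[2-methoxy-4-(methoxymethoxy)-6-(triisopropylsilyloxy)phenyl]propanoyl}-1,3-oxazolidin-2-one; 10 1-bromo-3-methylbut-2-ene
Product: 12 (4S)-4-benzyl-3-[(2S)-2-{[2-methoxy-4-(methoxymethoxy)-6-(triisopropylsilyloxy)phenyl]methyl}-5-methylhex-4-enoyl]-1,3-oxazolidin-2-one, via sodium Z-enolate 11 (not isolated)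
Conditions: NaN(SiMe3)2, THF, −78 °C; then 10, −78 → −40 °C
Reagents that add atoms: none
Why: Evans asymmetric alkylation: the sodium-chelated Z-enolate 11 should be attacked by the allylic bromide on the face opposite the C4 benzyl group of the auxiliary, which sets the chain centre as S (the arylmethyl group outranks the prenyl group); allylic bromides are among the best electrophiles for this enolate.

**Step 7**
Reactants: 12 (4S)-4-benzyl-3-[(2S)-2-{[2-methoxy-4-(methoxymethoxy)-6-(triisopropylsilyloxy)phenyl]methyl}-5-methylhex-4-enoyl]-1,3-oxazolidin-2-one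
Product: 13 benzyl (2S)-2-{[2-methoxy-4-(methoxymethoxy)-6-(triisopropylsilyloxy)phenyl]methyl}-5-methylhex-4-enoate
Conditions: BnOH, n-BuLi, THF, 0 °C
Reagents that add atoms: benzyl alcohol (as lithium benzyloxide), OCc1ccccc1
Why: Transesterification with lithium benzyloxide attacks the exocyclic imide carbonyl even in α-branched cases and at 0 °C should leave the α-centre untouched; the auxiliary is recovered.

**Step 8**
Reactants: 13 benzyl (2S)-2-{[2-methoxy-4-(methoxymethoxy)-6-(triisopropylsilyloxy)phenyl]methyl}-5-methylhex-4-enoate
Product: 15 (3S)-3-{[2-methoxy-4-(methoxymethoxy)-6-(triisopropylsilyloxy)phenyl]methyl}-2,6-dimethylhept-5-en-2-ol, via methyl ketone 14 (not isolated)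
Conditions: MeMgBr (4 equiv), LaCl3·2LiCl (0.3 equiv), THF, 0 °C
Reagents that add atoms: methylmagnesium bromide, C[Mg]Br
Why: Double Grignard addition to the ester through ketone 14 builds the carbinol; the lanthanum salt raises carbonyl reactivity and suppresses enolisation, so the adjacent stereocentre should be retained.

**Step 9**
Reactants: 15 (3S)-3-{[2-methoxy-4-(methoxymethoxy)-6-(triisopropylsilyloxy)phenyl]methyl}-2,6-dimethylhept-5-en-2-ol
Product: 17 (3S)-3-{[3-iodo-2-methoxy-4-(methoxymethoxy)-6-(triisopropylsilyloxy)phenyl]methyl}-2,6-dimethylhept-5-en-2-ol, via dilithio intermediate 16 (not isolated)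
Conditions: n-BuLi (2.3 equiv), TMEDA, THF, −78 → −30 °C; then ICH2CH2I, −78 °C
Reagents that add atoms: 1,2-diiodoethane, ICCI
Why: Directed ortho-metalation: the first equivalent of base forms the lithium alkoxide and the second removes the ring proton flanked by the acetal and the methoxy group (two cooperating directing groups), while the other ring proton is shielded by the silyl ether; 1,2-diiodoethane transfers iodine to the aryllithium without attacking the alkene, which elemental iodine and the neighbouring alkoxide could cyclise.

**Step 10**
Reactants: 17 (3S)-3-{[3-iodo-2-methoxy-4-(methoxymethoxy)-6-(triisopropylsilyloxy)phenyl]methyl}-2,6-dimethylhept-5-en-2-ol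
Product: 18 4-[(2S)-2-(2-hydroxypropan-2-yl)-5-methylhex-4-en-1-yl]-2-iodo-3-methoxy-5-(triisopropylsilyloxy)phenol
Conditions: NaHSO4·SiO2, CH2Cl2, rt
Reagents that add atoms: none
Why: Mild heterogeneous acid-catalysed hydrolysis of the phenolic acetal should spare the silyl ether, the tertiary alcohol, the alkene and the C–I bond; because O7 is silylated, no phenol is available for chroman formation.

**Step 11**
Reactants: 19 2,4-dihydroxybenzaldehyde
Product: 20 2,4-bis(triisopropylsilyloxy)benzaldehyde
Conditions: TIPSCl (2.4 equiv), imidazole, DMF, 40 °C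
Reagents that add atoms: chlorotriisopropylsilane, CC(C)[Si](Cl)(C(C)C)C(C)C
Why: Double silyl ether formation; gentle heating is needed for the chelated ortho hydroxyl.

**Step 12**
Reactants: 20 2,4-bis(triisopropylsilyloxy)benzaldehyde
Product: 21 1-ethynyl-2,4-bis(triisopropylsilyloxy)benzene
Conditions: Me3SiCHN2, n-BuLi, THF, −78 °C → rt
Reagents that add atoms: (trimethylsilyl)diazomethane, C[Si](C)(C)C=[N+]=[N-]
Why: Colvin-type one-carbon homologation (the silyl variant of the Seyferth–Gilbert reaction): the lithiated diazo reagent adds to the aldehyde, Peterson elimination gives the diazoalkene, loss of N2 gives the alkylidene carbene and a 1,2-hydrogen shift gives the alkyne; the aprotic medium should keep the aryl silyl ethers, which methanolic carbonate would endanger.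

**Step 13**
Reactants: 18 4-[(2S)-2-(2-hydroxypropan-2-yl)-5-methylhex-4-en-1-yl]-2-iodo-3-methoxy-5-(triisopropylsilyloxy)phenol; 21 1-ethynyl-2,4-bis(triisopropylsilyloxy)benzene; 22 carbon monoxide
Product: 25 2-[2,4-bis(triisopropylsilyloxy)phenyl]-6-[(2S)-2-(2-hydroxypropan-2-yl)-5-methylhex-4-en-1-yl]-5-methoxy-7-(triisopropylsilyloxy)-4H-chromen-4-one, via alkynyl ketone 23 (not isolated), via enaminone 24 (not isolated)
Conditions: PdCl2(PPh3)2 (5 mol %), CO (10 bar), Et2NH, 100 °C
Reagents that add atoms: none
Why: The divalent palladium precatalyst is reduced in the flask to zerovalent palladium, which inserts into the C4a–I bond; CO then inserts to give the aroyl complex, the amine-deprotonated alkyne is transferred to palladium, and reductive elimination releases alkynyl ketone 23 (C4a–C4 and C4–C3 formed). Diethylamine adds to 23 in conjugate fashion to give enaminone 24, and the ortho phenol oxygen then attacks the amine-bearing carbon and expels the amine (O1–C2 formed), an addition–elimination that amounts to a 6-endo closure of ring C. The closest known reaction type is the carbonylative Sonogashira coupling of 2-iodophenols with terminal alkynes in a secondary amine, with cyclisation to the flavone in the same flask. No stereocentre is created; C2 is set in step 14. The selectivities needed are flavone over the five-membered aurone, which the enaminone pathway in the amine solvent should secure, and carbonylative over direct coupling, which CO pressure and the absence of a copper co-catalyst should secure. The iodide lies between a hydroxyl and a methoxy group, which slows oxidative addition (hence the temperature) but places O1 exactly where closure needs it; O7 is silylated and meta to the new ketone, so only one phenol can close. The chain alkene and tertiary alcohol are spectators, and the triisopropylsilyl ethers should withstand the hot amine.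

**Step 14**
Reactants: 25 tris-silylated flavone (product of step 13)
Product: 26 (2S)-2-[2,4-bis(triisopropylsilyloxy)phenyl]-6-[(2S)-2-(2-hydroxypropan-2-yl)-5-methylhex-4-en-1-yl]-5-methoxy-7-(triisopropylsilyloxy)-2,3-dihydro-4H-chromen-4-one
Conditions: Cu(OAc)2 (5 mol %), (S)-DTBM-SEGPHOS (5.5 mol %), (EtO)2MeSiH, t-BuOH, PhMe, 0 °C → rt
Reagents that add atoms: none
Why: Copper-hydride-catalysed asymmetric conjugate reduction, a reaction type established for chromones: the ligated monovalent copper hydride formed from Cu(OAc)2, the bisphosphine and the silane adds hydride to C2 and tert-butanol protonates the copper enolate. The chiral bisphosphine alone decides the face (Re face of C2, giving 2S) because the chain centre is too remote to bias it, and the isolated trisubstituted alkene is not a substrate for the copper hydride.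

**Step 15**
Reactants: 26 tris-silylated (2S)-flavanone (product of step 14)
Product: 27 (2S)-2-(2,4-dihydroxyphenyl)-7-hydroxy-6-[(2S)-2-(2-hydroxypropan-2-yl)-5-methylhex-4-en-1-yl]-5-methoxy-2,3-dihydro-4H-chromen-4-one
Conditions: Bu4NF, AcOH (1:1), THF, 0 °C → rt
Reagents that add atoms: none
Why: Fluoride cleaves the three aryl silyl ethers (strong Si–F bond, phenoxide leaving groups), and acetic acid keeps the medium near neutral, so neither base-induced opening of the flavanone, which would scramble C2, nor acid-induced reaction of the tertiary alcohol or the prenyl alkene should occur.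

## Compound list

1 | 2,4-dihydroxy-6-methoxybenzaldehyde | COc1cc(O)cc(O)c1C=O | starting material
2 | 2-hydroxy-6-methoxy-4-(methoxymethoxy)benzaldehyde | COCOc1cc(O)c(C=O)c(OC)c1 | intermediate
3 | 2-methoxy-4-(methoxymethoxy)-6-(triisopropylsilyloxy)benzaldehyde | COCOc1cc(OC)c(C=O)c(O[Si](C(C)C)(C(C)C)C(C)C)c1 | intermediate
4 | benzyl (triphenylphosphoranylidene)acetate | O=C(C=P(c1ccccc1)(c1ccccc1)c1ccccc1)OCc1ccccc1 | starting material
5 | benzyl (2E)-3-[2-methoxy-4-(methoxymethoxy)-6-(triisopropylsilyloxy)phenyl]prop-2-enoate | COCOc1cc(OC)c(/C=C/C(=O)OCc2ccccc2)c(O[Si](C(C)C)(C(C)C)C(C)C)c1 | intermediate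
6 | 3-[2-methoxy-4-(methoxymethoxy)-6-(triisopropylsilyloxy)phenyl]propanoic acid | COCOc1cc(OC)c(CCC(=O)O)c(O[Si](C(C)C)(C(C)C)C(C)C)c1 | intermediate
7 | (4S)-4-benzyl-1,3-oxazolidin-2-one | O=C1N[C@@H](Cc2ccccc2)CO1 | starting material
8 | 2,2-dimethylpropanoic 3-[2-methoxy-4-(methoxymethoxy)-6-(triisopropylsilyloxy)phenyl]propanoic anhydride | COCOc1cc(OC)c(CCC(=O)OC(=O)C(C)(C)C)c(O[Si](C(C)C)(C(C)C)C(C)C)c1 | intermediate (not isolated)
9 | (4S)-4-benzyl-3-{3-[2-methoxy-4-(methoxymethoxy)-6-(triisopropylsilyloxy)phenyl]propanoyl}-1,3-oxazolidin-2-one | COCOc1cc(OC)c(CCC(=O)N2[C@@H](Cc3ccccc3)COC2=O)c(O[Si](C(C)C)(C(C)C)C(C)C)c1 | intermediate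
10 | 1-bromo-3-methylbut-2-ene (prenyl bromide) | CC(C)=CCBr | starting material
11 | sodium (1Z)-1-[(4S)-4-benzyl-2-oxo-1,3-oxazolidin-3-yl]-3-[2-methoxy-4-(methoxymethoxy)-6-(triisopropylsilyloxy)phenyl]prop-1-en-1-olate | COCOc1cc(OC)c(C/C=C(\[O-])N2[C@@H](Cc3ccccc3)COC2=O)c(O[Si](C(C)C)(C(C)C)C(C)C)c1.[Na+] | intermediate (not isolated)
12 | (4S)-4-benzyl-3-[(2S)-2-{[2-methoxy-4-(methoxymethoxy)-6-(triisopropylsilyloxy)phenyl]methyl}-5-methylhex-4-enoyl]-1,3-oxazolidin-2-one | COCOc1cc(OC)c(C[C@H](CC=C(C)C)C(=O)N2[C@@H](Cc3ccccc3)COC2=O)c(O[Si](C(C)C)(C(C)C)C(C)C)c1 | intermediate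
13 | benzyl (2S)-2-{[2-methoxy-4-(methoxymethoxy)-6-(triisopropylsilyloxy)phenyl]methyl}-5-methylhex-4-enoate | COCOc1cc(OC)c(C[C@H](CC=C(C)C)C(=O)OCc2ccccc2)c(O[Si](C(C)C)(C(C)C)C(C)C)c1 | intermediate
14 | (3S)-3-{[2-methoxy-4-(methoxymethoxy)-6-(triisopropylsilyloxy)phenyl]methyl}-6-methylhept-5-en-2-one | COCOc1cc(OC)c(C[C@H](CC=C(C)C)C(C)=O)c(O[Si](C(C)C)(C(C)C)C(C)C)c1 | intermediate (not isolated)
15 | (3S)-3-{[2-methoxy-4-(methoxymethoxy)-6-(triisopropylsilyloxy)phenyl]methyl}-2,6-dimethylhept-5-en-2-ol | COCOc1cc(OC)c(C[C@H](CC=C(C)C)C(C)(C)O)c(O[Si](C(C)C)(C(C)C)C(C)C)c1 | intermediate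
16 | dilithio derivative of 15: lithium alkoxide of the carbinol and aryllithium at the ring carbon between the methoxy and methoxymethoxy groups | COCOc1cc(O[Si](C(C)C)(C(C)C)C(C)C)c(C[C@H](CC=C(C)C)C(C)(C)O[Li])c(OC)c1[Li] | intermediate (not isolated)
17 | (3S)-3-{[3-iodo-2-methoxy-4-(methoxymethoxy)-6-(triisopropylsilyloxy)phenyl]methyl}-2,6-dimethylhept-5-en-2-ol | COCOc1cc(O[Si](C(C)C)(C(C)C)C(C)C)c(C[C@H](CC=C(C)C)C(C)(C)O)c(OC)c1I | intermediate
18 | 4-[(2S)-2-(2-hydroxypropan-2-yl)-5-methylhex-4-en-1-yl]-2-iodo-3-methoxy-5-(triisopropylsilyloxy)phenol | COc1c(C[C@H](CC=C(C)C)C(C)(C)O)c(O[Si](C(C)C)(C(C)C)C(C)C)cc(O)c1I | intermediate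
19 | 2,4-dihydroxybenzaldehyde | O=Cc1ccc(O)cc1O | starting material
20 | 2,4-bis(triisopropylsilyloxy)benzaldehyde | O=Cc1ccc(O[Si](C(C)C)(C(C)C)C(C)C)cc1O[Si](C(C)C)(C(C)C)C(C)C | intermediate
21 | 1-ethynyl-2,4-bis(triisopropylsilyloxy)benzene | C#Cc1ccc(O[Si](C(C)C)(C(C)C)C(C)C)cc1O[Si](C(C)C)(C(C)C)C(C)C | intermediate
22 | carbon monoxide | [C-]#[O+] | starting material
23 | 3-[2,4-bis(triisopropylsilyloxy)phenyl]-1-{2-hydroxy-5-[(2S)-2-(2-hydroxypropan-2-yl)-5-methylhex-4-en-1-yl]-6-methoxy-4-(triisopropylsilyloxy)phenyl}prop-2-yn-1-one | COc1c(C[C@H](CC=C(C)C)C(C)(C)O)c(O[Si](C(C)C)(C(C)C)C(C)C)cc(O)c1C(=O)C#Cc1ccc(O[Si](C(C)C)(C(C)C)C(C)C)cc1O[Si](C(C)C)(C(C)C)C(C)C | intermediate (not isolated)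
24 | 3-[2,4-bis(triisopropylsilyloxy)phenyl]-3-(diethylamino)-1-{2-hydroxy-5-[(2S)-2-(2-hydroxypropan-2-yl)-5-methylhex-4-en-1-yl]-6-methoxy-4-(triisopropylsilyloxy)phenyl}prop-2-en-1-one (alkene geometry not defined) | COc1c(C[C@H](CC=C(C)C)C(C)(C)O)c(O[Si](C(C)C)(C(C)C)C(C)C)cc(O)c1C(=O)C=C(N(CC)CC)c1ccc(O[Si](C(C)C)(C(C)C)C(C)C)cc1O[Si](C(C)C)(C(C)C)C(C)C | intermediate (not isolated)
25 | 2-[2,4-bis(triisopropylsilyloxy)phenyl]-6-[(2S)-2-(2-hydroxypropan-2-yl)-5-methylhex-4-en-1-yl]-5-methoxy-7-(triisopropylsilyloxy)-4H-chromen-4-one | COc1c(C[C@H](CC=C(C)C)C(C)(C)O)c(O[Si](C(C)C)(C(C)C)C(C)C)cc2c1C(=O)C=C(c1ccc(O[Si](C(C)C)(C(C)C)C(C)C)cc1O[Si](C(C)C)(C(C)C)C(C)C)O2 | intermediate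
26 | (2S)-2-[2,4-bis(triisopropylsilyloxy)phenyl]-6-[(2S)-2-(2-hydroxypropan-2-yl)-5-methylhex-4-en-1-yl]-5-methoxy-7-(triisopropylsilyloxy)-2,3-dihydro-4H-chromen-4-one | COc1c(C[C@H](CC=C(C)C)C(C)(C)O)c(O[Si](C(C)C)(C(C)C)C(C)C)cc2c1C(=O)C[C@@H](c1ccc(O[Si](C(C)C)(C(C)C)C(C)C)cc1O[Si](C(C)C)(C(C)C)C(C)C)O2 | intermediate
27 | (2S)-2-(2,4-dihydroxyphenyl)-7-hydroxy-6-[(2S)-2-(2-hydroxypropan-2-yl)-5-methylhex-4-en-1-yl]-5-methoxy-2,3-dihydro-4H-chromen-4-one (CNP0298187.1) | COc1c(C[C@H](CC=C(C)C)C(C)(C)O)c(O)cc2c1C(=O)C[C@@H](c1ccc(O)cc1O)O2 | target

## Step count and least certain steps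

Total step count: 15 (ring A branch, steps 1 to 10; ring B branch, steps 11 and 12; union and end game, steps 13 to 15). Longest linear sequence: 13 steps (1 to 10, then 13, 14 and 15).

**Step 13 (key step).**
- What may go wrong: oxidative addition at the electron-rich, doubly ortho-substituted C–I bond may be slow under CO. The aroyl complex may be captured by the amine solvent (aminocarbonylation). The alkyne may couple before CO inserts and then cyclise to a five-membered ring. Closure may by-pass the enaminone and go 5-exo.
- Fallback: it sets out from 15 and 21 and returns at 25. Alkyne 21 is deprotonated with n-BuLi and acylated with N-methoxy-N-methylcarbamoyl chloride to give 3-[2,4-bis(triisopropylsilyloxy)phenyl]-N-methoxy-N-methylprop-2-ynamide F1. Compound 15 is metalated exactly as in step 9 to 16, which is added to F1 to give the acetal-protected alkynyl ketone 3-[2,4-bis(triisopropylsilyloxy)phenyl]-1-{3-[(2S)-2-(2-hydroxypropan-2-yl)-5-methylhex-4-en-1-yl]-2-methoxy-6-(methoxymethoxy)-4-(triisopropylsilyloxy)phenyl}prop-2-yn-1-one F2. NaHSO4·SiO2 then frees the phenol to give 23, and warming 23 in Et2NH/EtOH closes ring C through 24 to 25. The same three bonds are made, but stepwise and without palladium.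

**Step 14.**
- What may go wrong: turnover may fail because the β-carbon carries both an oxygen and an aryl group with a bulky ortho silyloxy substituent. The C4 carbonyl may be over-reduced once the ketone is released. Facial discrimination may be insufficient.
- Fallback: it sets out from 25 and returns at 26. Conjugate reduction with LiBH(s-Bu)3 (THF, −78 °C) should give 26 together with its C2 epimer, the (2R)-flavanone F3. Transfer hydrogenation of the mixture with RuCl(p-cymene)[(R,R)-TsDPEN] and HCO2H/Et3N is expected, by the usual sense of this catalyst family with aryl ketones, to reduce the 2R epimer faster to the cis (2R,4R)-flavan-4-ol F4. Unreacted 26 is then separated by chromatography.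

**Step 9.**
- What may go wrong: the silyl group may migrate from O7 to the chain alkoxide. Metalation may occur next to the silyl ether and be followed by an oxygen-to-carbon silyl shift. Metalation may be incomplete.
- Fallback: it sets out from 15 and returns at 18. The acetal is removed first with NaHSO4·SiO2 to give (3S)-3-{[4-hydroxy-2-methoxy-6-(triisopropylsilyloxy)phenyl]methyl}-2,6-dimethylhept-5-en-2-ol F5. The free phenol is then iodinated with the morpholine–iodine complex in CH2Cl2 at low temperature. Here the site is chosen by steric shielding of C8 by the silyl ether instead of by chelation; the electronic preference between the two ortho sites is small, so this selectivity is less secure than in the main route.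

**Step 10.**
- What may go wrong: acid may ionise the tertiary alcohol, add to or cyclise the alkene, or cause protodeiodination of the electron-rich iodoarene.
- Fallback: it sets out from 17 and returns at 18. Non-protic acetal cleavage by silyl transfer (Me3SiOSO2CF3, 2,2′-bipyridyl, CH2Cl2, 0 °C) should give the bis(trimethylsilyl) ether {[(3S)-3-{[3-iodo-2-methoxy-6-(triisopropylsilyloxy)-4-(trimethylsilyloxy)phenyl]methyl}-2,6-dimethylhept-5-en-2-yl]oxy}trimethylsilane F6. Its two trimethylsilyl groups are removed with K2CO3 in MeOH at 0 °C.

**Step 12.**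
- What may go wrong: the ortho silyl group may transfer to the alkoxide formed on addition before the Peterson elimination takes place, or an aryl silyl ether may be lost.
- Fallback: it sets out from 20 and returns at 21 by the Corey–Fuchs sequence. CBr4, PPh3 and Zn in CH2Cl2 give 1-(2,2-dibromoethenyl)-2,4-bis(triisopropylsilyloxy)benzene F7 without a free alkoxide. n-BuLi (2.1 equiv, THF, −78 °C) followed by water then gives the alkyne.

## Further compounds

F1 | step 13 | 3-[2,4-bis(triisopropylsilyloxy)phenyl]-N-methoxy-N-methylprop-2-ynamide | CON(C)C(=O)C#Cc1ccc(O[Si](C(C)C)(C(C)C)C(C)C)cc1O[Si](C(C)C)(C(C)C)C(C)C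
F2 | step 13 | 3-[2,4-bis(triisopropylsilyloxy)phenyl]-1-{3-[(2S)-2-(2-hydroxypropan-2-yl)-5-methylhex-4-en-1-yl]-2-methoxy-6-(methoxymethoxy)-4-(triisopropylsilyloxy)phenyl}prop-2-yn-1-one | COCOc1cc(O[Si](C(C)C)(C(C)C)C(C)C)c(C[C@H](CC=C(C)C)C(C)(C)O)c(OC)c1C(=O)C#Cc1ccc(O[Si](C(C)C)(C(C)C)C(C)C)cc1O[Si](C(C)C)(C(C)C)C(C)C
F3 | step 14 | (2R)-2-[2,4-bis(triisopropylsilyloxy)phenyl]-6-[(2S)-2-(2-hydroxypropan-2-yl)-5-methylhex-4-en-1-yl]-5-methoxy-7-(triisopropylsilyloxy)-2,3-dihydro-4H-chromen-4-one | COc1c(C[C@H](CC=C(C)C)C(C)(C)O)c(O[Si](C(C)C)(C(C)C)C(C)C)cc2c1C(=O)C[C@H](c1ccc(O[Si](C(C)C)(C(C)C)C(C)C)cc1O[Si](C(C)C)(C(C)C)C(C)C)O2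
F4 | step 14 | (2R,4R)-2-[2,4-bis(triisopropylsilyloxy)phenyl]-6-[(2S)-2-(2-hydroxypropan-2-yl)-5-methylhex-4-en-1-yl]-5-methoxy-7-(triisopropylsilyloxy)-3,4-dihydro-2H-chromen-4-ol | COc1c(C[C@H](CC=C(C)C)C(C)(C)O)c(O[Si](C(C)C)(C(C)C)C(C)C)cc2c1[C@H](O)C[C@H](c1ccc(O[Si](C(C)C)(C(C)C)C(C)C)cc1O[Si](C(C)C)(C(C)C)C(C)C)O2
F5 | step 9 | (3S)-3-{[4-hydroxy-2-methoxy-6-(triisopropylsilyloxy)phenyl]methyl}-2,6-dimethylhept-5-en-2-ol | COc1cc(O)cc(O[Si](C(C)C)(C(C)C)C(C)C)c1C[C@H](CC=C(C)C)C(C)(C)O
F6 | step 10 | {[(3S)-3-{[3-iodo-2-methoxy-6-(triisopropylsilyloxy)-4-(trimethylsilyloxy)phenyl]methyl}-2,6-dimethylhept-5-en-2-yl]oxy}trimethylsilane | COc1c(C[C@H](CC=C(C)C)C(C)(C)O[Si](C)(C)C)c(O[Si](C(C)C)(C(C)C)C(C)C)cc(O[Si](C)(C)C)c1I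
F7 | step 12 | 1-(2,2-dibromoethenyl)-2,4-bis(triisopropylsilyloxy)benzene | BrC(Br)=Cc1ccc(O[Si](C(C)C)(C(C)C)C(C)C)cc1O[Si](C(C)C)(C(C)C)C(C)C
A1 | alternative 1 | 4-bromo-3-methoxy-5-(methoxymethoxy)-2-[(4-methylbenzenesulfonyl)methyl]phenol | COc1c(CS(=O)(=O)c2ccc(C)cc2)c(O)cc(OCOC)c1Br
A2 | alternative 1 | 2-chloro-5-methylhex-4-enal (racemic) | CC(C)=CCC(Cl)C=O
A3 | alternative 1 | (3S)-6-bromo-5-methoxy-7-(methoxymethoxy)-3-(3-methylbut-2-en-1-yl)-3,4-dihydro-2H-chromen-2-one | COc1c2C[C@H](CC=C(C)C)C(=O)Oc2cc(OCOC)c1Br
A4 | alternative 2 | (2S)-7-acetoxy-2-(2,4-diacetoxyphenyl)-5-methoxy-6-(3-methylbut-2-en-1-yl)-2,3-dihydro-4H-chromen-4-one | COc1c(CC=C(C)C)c(OC(C)=O)cc2c1C(=O)C[C@@H](c1ccc(OC(C)=O)cc1OC(C)=O)O2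
A5 | alternative 2 | (2S)-7-acetoxy-2-(2,4-diacetoxyphenyl)-6-[(2S)-2-(2-hydroxypropan-2-yl)-5-methylhex-4-en-1-yl]-5-methoxy-2,3-dihydro-4H-chromen-4-one | COc1c(C[C@H](CC=C(C)C)C(C)(C)O)c(OC(C)=O)cc2c1C(=O)C[C@@H](c1ccc(OC(C)=O)cc1OC(C)=O)O2
A6 | alternative 3 | 3-(triisopropylsilyloxy)cyclobut-2-en-1-one | O=C1CC(O[Si](C(C)C)(C(C)C)C(C)C)=C1
A7 | alternative 3 | triethyl{[(3S)-3-(3-methoxyprop-2-yn-1-yl)-2,6-dimethylhept-5-en-2-yl]oxy}silane | COC#CC[C@H](CC=C(C)C)C(C)(C)O[Si](CC)(CC)CC
A8 | alternative 3 | 3-methoxy-2-[(2S)-5-methyl-2-{2-[(triethylsilyl)oxy]propan-2-yl}hex-4-en-1-yl]-5-(triisopropylsilyloxy)phenol | COc1c(C[C@H](CC=C(C)C)C(C)(C)O[Si](CC)(CC)CC)c(O)cc(O[Si](C(C)C)(C(C)C)C(C)C)c1
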